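Ring A is disconnected as a 1-acylcyclohexene: its exocyclic alkene (alkylidene ring carbon to the bridging CH) is the 1,3-transposed form of a ring enone. The key step joins an alkynal and isobutyraldehyde trimethylsilyl enol ether in one flask: an enantioselective Mukaiyama aldol makes the bond between the future CHBr carbon and the gem-dimethyl carbon, and carbonyl–alkyne metathesis then makes the bond between the ring CH2 (former aldehyde carbon) and the alkylidene carbon. The precursor is an acyclic ynal hanging from a bromocyclohexane; the resulting ketone later closes the cyclopentane by aldol and is erased by reductive alkene transposition.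

Key step: step 10

Ring names used below: ring A = bromo-dimethylcyclohexylidene ring; ring B = cyclohexane of the hydrindane; ring C = its cyclopentane.

Assumption: the N-tosyl-L-valine-derived oxazaborolidinone is taken to direct Si-face attack on the aldehyde with enol silane 17 as it does with isobutyrate ketene silyl acetals (3R carbinol); if a model aldol shows the opposite sense, the D-valine ligand is used.

Step 1
Reactants: 1 2-(2-bromoethyl)-1,3-dioxolane; 2 lithium acetylide–ethylenediamine complex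
Product: 3 2-(but-3-yn-1-yl)-1,3-dioxolane
Conditions: DMSO, 0 → 23 °C
Reagents that add atoms: none
Why: SN2 alkylation of lithium acetylide by the primary bromide in DMSO is a standard route to terminal alkynes; no stereocentre is formed.

Step 2
Reactants: 4 2-methylcyclohexane-1,3-dione; 5 allyl bromide
Product: 6 2-allyl-2-methylcyclohexane-1,3-dione
Conditions: NaOH (1 M), H2O, 23 °C
Reagents that add atoms: none
Why: C-alkylation of the stabilised 1,3-diketone enolate with an allylic bromide builds the quaternary methyl-bearing carbon of ring B; the product is achiral.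

Step 3
Reactants: 6 2-allyl-2-methylcyclohexane-1,3-dione
Product: 7 (2R,3R)-2-allyl-3-hydroxy-2-methylcyclohexan-1-one
Conditions: (S)-Me-CBS oxazaborolidine (20 mol%), catecholborane, toluene, −78 °C
Reagents that add atoms: none
Why: Corey–Bakshi–Shibata reduction desymmetrises the enantiotopic carbonyls, hydride arriving anti to the larger allyl group (hydroxyl cis to allyl) and the (S)-catalyst, which reads the quaternary carbon as the large substituent, selecting the carbonyl that gives the 3R carbinol, so both stereocentres are set here.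

Step 4
Reactants: 7 (2R,3R)-2-allyl-3-hydroxy-2-methylcyclohexan-1-one
Product: 8 (2S,3S)-2-allyl-3-bromo-2-methylcyclohexan-1-one
Conditions: PPh3, CBr4, CH2Cl2, 0 → 23 °C
Reagents that add atoms: tetrabromomethane, BrC(Br)(Br)Br
Why: Appel reaction, in which bromide displaces the alkoxyphosphonium group by SN2 with inversion to give the 3S bromide (trans to allyl), while the quaternary α-carbon rules out elimination towards the ketone.

Step 5
Reactants: 8 (2S,3S)-2-allyl-3-bromo-2-methylcyclohexan-1-one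
Product: 9 (1S,2S)-1-allyl-2-bromo-1-methyl-6-methylidenecyclohexane
Conditions: Ph3PCH3Br, KOt-Bu, toluene, 23 → 80 °C
Reagents that add atoms: methyltriphenylphosphonium bromide, C[P+](c1ccccc1)(c1ccccc1)c1ccccc1.[Br-]
Why: Wittig methylenation of the hindered ketone installs the carbon that becomes the ring C methine; the equatorial bromide has no antiperiplanar hydrogen and should survive the basic ylide.

Step 6
Reactants: 9 (1S,2S)-1-allyl-2-bromo-1-methyl-6-methylidenecyclohexane
Product: 11 (3S,4S)-3-allyl-4-bromo-3-methyl-2-methylidenecyclohexan-1-one, via allylic alcohol 10 (not isolated)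
Conditions: SeO2 (20 mol%), t-BuOOH, CH2Cl2, 23 °C; then Dess–Martin periodinane, NaHCO3, 23 °C
Reagents that add atoms: tert-butyl hydroperoxide, CC(C)(C)OO
Why: SeO2-catalysed allylic hydroxylation (ene reaction then [2,3]-shift) can only occur at the single allylic CH2 of the 1,1-disubstituted alkene, and Dess–Martin oxidation of the alcohol gives the cisoid α-methylene ketone, a net 1,2-carbonyl transposition without a new stereocentre.

Step 7
Reactants: 11 (3S,4S)-3-allyl-4-bromo-3-methyl-2-methylidenecyclohexan-1-one; 3 2-(but-3-yn-1-yl)-1,3-dioxolane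
Product: 13 (2S,3S,4S)-3-allyl-4-bromo-2-[5-(1,3-dioxolan-2-yl)pent-2-yn-1-yl]-3-methylcyclohexan-1-one, via diethylalkynylalane 12 (not isolated)
Conditions: 3, n-BuLi, THF, −78 °C; Et2AlCl, −78 → 0 °C; then 11, Et2O–toluene, −15 → 23 °C; aq Rochelle salt, 0 °C
Reagents that add atoms: none
Why: Conjugate addition of a diethylalkynylalane to a cisoid enone through a six-membered transition state joins the alkyne to the exocyclic CH2, and cold axial protonation of the aluminium enolate anti to the axial methyl group places the side chain equatorial (2S), trans to allyl.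

Step 8
Reactants: 13 (2S,3S,4S)-3-allyl-4-bromo-2-[5-(1,3-dioxolan-2-yl)pent-2-yn-1-yl]-3-methylcyclohexan-1-one
Product: 14 (1R,2S,3S,4S)-3-allyl-4-bromo-2-[5-(1,3-dioxolan-2-yl)pent-2-yn-1-yl]-1,3-dimethylcyclohexan-1-ol
Conditions: MeMgBr, CeCl3, THF, −78 °C
Reagents that add atoms: methylmagnesium bromide, C[Mg]Br
Why: Organocerium 1,2-addition, non-basic enough to spare the γ-bromo ketone; the axial methyl group on the neighbouring quaternary carbon blocks axial attack, so methyl enters equatorially and the new carbinol (1R) has its hydroxyl axial, cis to that methyl group as in the target.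

Step 9
Reactants: 14 (1R,2S,3S,4S)-3-allyl-4-bromo-2-[5-(1,3-dioxolan-2-yl)pent-2-yn-1-yl]-1,3-dimethylcyclohexan-1-ol
Product: 16 6-[(1S,2S,3S,6R)-2-allyl-3-bromo-2,6-dimethyl-6-(triethylsilyloxy)cyclohexyl]hex-4-ynal, via collidinium acetal salt 15 (not isolated)
Conditions: Et3SiOTf (3.5 equiv), 2,4,6-collidine, CH2Cl2, 0 → 23 °C; then H2O, 23 °C
Reagents that add atoms: triethylsilyl trifluoromethanesulfonate, CC[Si](CC)(CC)OS(=O)(=O)C(F)(F)F; water, O
Why: Silyl triflate and collidine silylate the tertiary alcohol and open the dioxolane to a collidinium N,O-acetal that water hydrolyses to the aldehyde (silyl triflate–pyridine acetal cleavage), so no aqueous acid is needed and no stereocentre changes.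

Step 10
Reactants: 16 6-[(1S,2S,3S,6R)-2-allyl-3-bromo-2,6-dimethyl-6-(triethylsilyloxy)cyclohexyl]hex-4-ynal; 17 2-methyl-1-(trimethylsilyloxy)prop-1-ene
Product: 19 2-[(1S,2S,3S,6R)-2-allyl-3-bromo-2,6-dimethyl-6-(triethylsilyloxy)cyclohexyl]-1-[(4R)-4-hydroxy-3,3-dimethylcyclohex-1-en-1-yl]ethan-1-one, via silyl aldol aldehyde 18 (not isolated)
Conditions: 17 (1.3 equiv), oxazaborolidinone from N-tosyl-L-valine and BH3·THF (20 mol%), EtNO2, −78 °C; then Tf2NH (10 mol%), CH2Cl2, −78 → −20 °C; then 0.5 M HCl, THF, 0 °C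
Reagents that add atoms: none
Why: Proposed new method: the oxazaborolidinone-bound aldehyde of 16 is attacked on its Si face by the nucleophilic carbon of 17 in an open Mukaiyama transition state (bond between the carbinol carbon and the gem-dimethyl carbon) and silyl transfer releases the non-enolisable aldehyde 18; Tf2NH, as its silyl imide, then activates this aldehyde for attack by the tethered alkyne, and the vinyl cation collapses to an oxetene whose ring-opening gives the 1-acylcyclohexene (bond between the former aldehyde carbon and the future alkylidene carbon, first as C=C). The closest known reaction types are the oxazaborolidinone-promoted Mukaiyama (Kiyooka) aldol of the isobutyrate ketene silyl acetal with aliphatic aldehydes and the acid-promoted intramolecular alkyne–aldehyde metathesis of alkynals to cycloalkenyl ketones; running both in one flask with an aldehyde-level enol silane is new. Ring A closes in the 6-exo-dig mode, the 7-endo alternative being disfavoured by the tether length and by the alkyl-stabilised exocyclic vinyl cation. The only new stereocentre, the 4R carbinol, is controlled by the chiral Lewis acid, the distant ring B stereocentres having no influence. The step needs chemoselectivity for the single aldehyde of 16, secured because the product aldehyde is neopentylic and reacts more slowly with 17, and survival of the tertiary silyl ether and the bromide, secured by low temperature and catalytic acid.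

Step 11
Reactants: 19 2-[(1S,2S,3S,6R)-2-allyl-3-bromo-2,6-dimethyl-6-(triethylsilyloxy)cyclohexyl]-1-[(4R)-4-hydroxy-3,3-dimethylcyclohex-1-en-1-yl]ethan-1-one
Product: 20 2-[(1S,2S,3S,6R)-2-allyl-3-bromo-2,6-dimethyl-6-(triethylsilyloxy)cyclohexyl]-1-[(4S)-4-bromo-3,3-dimethylcyclohex-1-en-1-yl]ethan-1-one
Conditions: PPh3, CBr4, 2,6-lutidine, CH2Cl2, 0 → 23 °C
Reagents that add atoms: tetrabromomethane, BrC(Br)(Br)Br
Why: Appel reaction with SN2 inversion turns the 4R neopentylic carbinol of ring A into the 4S bromide of the target, and it is run while this is the only free hydroxyl in the molecule.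

Step 12
Reactants: 20 2-[(1S,2S,3S,6R)-2-allyl-3-bromo-2,6-dimethyl-6-(triethylsilyloxy)cyclohexyl]-1-[(4S)-4-bromo-3,3-dimethylcyclohex-1-en-1-yl]ethan-1-one
Product: 21 2-[(1S,2S,3S,6R)-3-bromo-2,6-dimethyl-2-(2-oxoethyl)-6-(triethylsilyloxy)cyclohexyl]-1-[(4S)-4-bromo-3,3-dimethylcyclohex-1-en-1-yl]ethan-1-one
Conditions: OsO4 (2 mol%), NaIO4, 2,6-lutidine, dioxane–H2O, 23 °C
Reagents that add atoms: sodium periodate, [Na+].[O-]I(=O)(=O)=O
Why: Lemieux–Johnson oxidation, in which OsO4 dihydroxylates the electron-rich terminal alkene much faster than the conjugated trisubstituted enone and NaIO4 cleaves the diol to the aldehyde; no stereocentre is touched.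

Step 13
Reactants: 21 2-[(1S,2S,3S,6R)-3-bromo-2,6-dimethyl-2-(2-oxoethyl)-6-(triethylsilyloxy)cyclohexyl]-1-[(4S)-4-bromo-3,3-dimethylcyclohex-1-en-1-yl]ethan-1-one
Product: 22 [(1S,2R,3aS,4S,7R,7aS)-4-bromo-2-hydroxy-3a,7-dimethyl-7-(triethylsilyloxy)octahydro-1H-inden-1-yl][(4S)-4-bromo-3,3-dimethylcyclohex-1-en-1-yl]methanone
Conditions: LiN(SiMe3)2, THF, −78 °C; AcOH, −78 °C
Reagents that add atoms: none
Why: Intramolecular aldol addition: the ketone can enolise only towards its α′-CH2, and its lithium enolate adds to the aldehyde through a chelated chair (Zimmerman–Traxler) transition state that closes ring C as a trans-fused hydrindane with the acyl group and the new hydroxyl cis, on the face of the ring-fusion hydrogen (1S,2R).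

Step 14
Reactants: 22 [(1S,2R,3aS,4S,7R,7aS)-4-bromo-2-hydroxy-3a,7-dimethyl-7-(triethylsilyloxy)octahydro-1H-inden-1-yl][(4S)-4-bromo-3,3-dimethylcyclohex-1-en-1-yl]methanone
Product: 24 (1S,2R,3aS,4S,7R,7aS)-4-bromo-1-{(E)-[(4S)-4-bromo-3,3-dimethylcyclohexylidene]methyl}-3a,7-dimethyl-7-(triethylsilyloxy)octahydro-1H-inden-2-ol, via tosylhydrazone 23 (not isolated)
Conditions: TsNHNH2, PPTS (cat.), THF, 50 °C; then catecholborane, CHCl3, 0 °C; NaOAc·3H2O, 60 °C
Reagents that add atoms: none
Why: Tosylhydrazone formation, catecholborane reduction and loss of sulfinate give an allylic diazene whose retro-ene loss of N2 (reductive 1,3-transposition) delivers hydrogen to the ring CH and moves the double bond exocyclic; the bulky hydrindanyl group sits pseudo-equatorial in the six-membered transition state and so ends trans to the new ring CH2 (E), from either hydrazine epimer.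

Step 15
Reactants: 24 (1S,2R,3aS,4S,7R,7aS)-4-bromo-1-{(E)-[(4S)-4-bromo-3,3-dimethylcyclohexylidene]methyl}-3a,7-dimethyl-7-(triethylsilyloxy)octahydro-1H-inden-2-ol
Product: 25 target
Conditions: HF·pyridine, pyridine–THF, 0 → 23 °C
Reagents that add atoms: none
Why: Fluoride-mediated cleavage of the tertiary triethylsilyl ether under buffered conditions should leave the secondary bromides, the alkene and all stereocentres untouched.

Compound list
1 | 2-(2-bromoethyl)-1,3-dioxolane | BrCCC1OCCO1 | starting material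
2 | lithium acetylide–ethylenediamine complex | [Li+].[C-]#C.NCCN | starting material
3 | 2-(but-3-yn-1-yl)-1,3-dioxolane | C#CCCC1OCCO1 | intermediate
4 | 2-methylcyclohexane-1,3-dione | CC1C(=O)CCCC1=O | starting material
5 | allyl bromide (3-bromoprop-1-ene) | C=CCBr | starting material
6 | 2-allyl-2-methylcyclohexane-1,3-dione | C=CCC1(C)C(=O)CCCC1=O | intermediate
7 | (2R,3R)-2-allyl-3-hydroxy-2-methylcyclohexan-1-one | C=CC[C@]1(C)[C@H](O)CCCC1=O | intermediate
8 | (2S,3S)-2-allyl-3-bromo-2-methylcyclohexan-1-one | C=CC[C@]1(C)[C@@H](Br)CCCC1=O | intermediate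
9 | (1S,2S)-1-allyl-2-bromo-1-methyl-6-methylidenecyclohexane | C=CC[C@]1(C)[C@@H](Br)CCCC1=C | intermediate
10 | (3S,4S)-3-allyl-4-bromo-3-methyl-2-methylidenecyclohexan-1-ol (both C-1 epimers) | C=CC[C@]1(C)[C@@H](Br)CCC(O)C1=C | intermediate
11 | (3S,4S)-3-allyl-4-bromo-3-methyl-2-methylidenecyclohexan-1-one | C=CC[C@]1(C)[C@@H](Br)CCC(=O)C1=C | intermediate
12 | diethyl[4-(1,3-dioxolan-2-yl)but-1-yn-1-yl]alane | CC[Al](CC)C#CCCC1OCCO1 | intermediate
13 | (2S,3S,4S)-3-allyl-4-bromo-2-[5-(1,3-dioxolan-2-yl)pent-2-yn-1-yl]-3-methylcyclohexan-1-one | C=CC[C@]1(C)[C@@H](Br)CCC(=O)[C@H]1CC#CCCC2OCCO2 | intermediate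
14 | (1R,2S,3S,4S)-3-allyl-4-bromo-2-[5-(1,3-dioxolan-2-yl)pent-2-yn-1-yl]-1,3-dimethylcyclohexan-1-ol | C=CC[C@]1(C)[C@@H](Br)CC[C@@](C)(O)[C@H]1CC#CCCC2OCCO2 | intermediate
15 | 1-{6-[(1S,2S,3S,6R)-2-allyl-3-bromo-2,6-dimethyl-6-(triethylsilyloxy)cyclohexyl]-1-[2-(triethylsilyloxy)ethoxy]hex-4-yn-1-yl}-2,4,6-trimethylpyridinium triflate (acetal carbon unassigned) | C=CC[C@]1(C)[C@@H](Br)CC[C@@](C)(O[Si](CC)(CC)CC)[C@H]1CC#CCCC(OCCO[Si](CC)(CC)CC)[n+]2c(C)cc(C)cc2C.[O-]S(=O)(=O)C(F)(F)F | intermediate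
16 | 6-[(1S,2S,3S,6R)-2-allyl-3-bromo-2,6-dimethyl-6-(triethylsilyloxy)cyclohexyl]hex-4-ynal | C=CC[C@]1(C)[C@@H](Br)CC[C@@](C)(O[Si](CC)(CC)CC)[C@H]1CC#CCCC=O | intermediate
17 | 2-methyl-1-(trimethylsilyloxy)prop-1-ene | CC(C)=CO[Si](C)(C)C | starting material
18 | (3R)-8-[(1S,2S,3S,6R)-2-allyl-3-bromo-2,6-dimethyl-6-(triethylsilyloxy)cyclohexyl]-2,2-dimethyl-3-(trimethylsilyloxy)oct-6-ynal | C=CC[C@]1(C)[C@@H](Br)CC[C@@](C)(O[Si](CC)(CC)CC)[C@H]1CC#CCC[C@@H](O[Si](C)(C)C)C(C)(C)C=O | intermediate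
19 | 2-[(1S,2S,3S,6R)-2-allyl-3-bromo-2,6-dimethyl-6-(triethylsilyloxy)cyclohexyl]-1-[(4R)-4-hydroxy-3,3-dimethylcyclohex-1-en-1-yl]ethan-1-one | C=CC[C@]1(C)[C@@H](Br)CC[C@@](C)(O[Si](CC)(CC)CC)[C@H]1CC(=O)C2=CC(C)(C)[C@H](O)CC2 | intermediate
20 | 2-[(1S,2S,3S,6R)-2-allyl-3-bromo-2,6-dimethyl-6-(triethylsilyloxy)cyclohexyl]-1-[(4S)-4-bromo-3,3-dimethylcyclohex-1-en-1-yl]ethan-1-one | C=CC[C@]1(C)[C@@H](Br)CC[C@@](C)(O[Si](CC)(CC)CC)[C@H]1CC(=O)C2=CC(C)(C)[C@@H](Br)CC2 | intermediate
21 | 2-[(1S,2S,3S,6R)-3-bromo-2,6-dimethyl-2-(2-oxoethyl)-6-(triethylsilyloxy)cyclohexyl]-1-[(4S)-4-bromo-3,3-dimethylcyclohex-1-en-1-yl]ethan-1-one | O=CC[C@]1(C)[C@@H](Br)CC[C@@](C)(O[Si](CC)(CC)CC)[C@H]1CC(=O)C2=CC(C)(C)[C@@H](Br)CC2 | intermediate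
22 | [(1S,2R,3aS,4S,7R,7aS)-4-bromo-2-hydroxy-3a,7-dimethyl-7-(triethylsilyloxy)octahydro-1H-inden-1-yl][(4S)-4-bromo-3,3-dimethylcyclohex-1-en-1-yl]methanone | O=C(C1=CC(C)(C)[C@@H](Br)CC1)[C@@H]2[C@H](O)C[C@]3(C)[C@@H](Br)CC[C@@](C)(O[Si](CC)(CC)CC)[C@@H]23 | intermediate
23 | N-tosylhydrazone of ketone 22 (C=N geometry unassigned) | Cc1ccc(cc1)S(=O)(=O)NN=C(C2=CC(C)(C)[C@@H](Br)CC2)[C@@H]3[C@H](O)C[C@]4(C)[C@@H](Br)CC[C@@](C)(O[Si](CC)(CC)CC)[C@@H]34 | intermediate
24 | (1S,2R,3aS,4S,7R,7aS)-4-bromo-1-{(E)-[(4S)-4-bromo-3,3-dimethylcyclohexylidene]methyl}-3a,7-dimethyl-7-(triethylsilyloxy)octahydro-1H-inden-2-ol | CC1(C)C/C(=C/[C@@H]2[C@H](O)C[C@]3(C)[C@@H](Br)CC[C@@](C)(O[Si](CC)(CC)CC)[C@@H]23)CC[C@@H]1Br | intermediate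
25 | (1S,2R,3aS,4S,7R,7aS)-4-bromo-1-{(E)-[(4S)-4-bromo-3,3-dimethylcyclohexylidene]methyl}-3a,7-dimethyloctahydro-1H-indene-2,7-diol | CC1(C)C/C(=C/[C@@H]2[C@H](O)C[C@]3(C)[C@@H](Br)CC[C@@](C)(O)[C@@H]23)CC[C@@H]1Br | target

Total step count: 15. Longest linear sequence: 14 steps (steps 2 to 15, from 2-methylcyclohexane-1,3-dione).

Steps most likely to fail

Step 10 (Proposed new method). The chiral Lewis acid may give poor facial control with the weakly nucleophilic aldehyde-level enol silane, or the metathesis stage may stall or strip the tertiary silyl ether before the alkyne attacks. The fallback sets out from 16 and returns to 19 with known reactions run separately. A Kiyooka aldol of 16 with 1-methoxy-2-methyl-1-(trimethylsilyloxy)prop-1-ene and the stoichiometric N-tosyl-L-valine/BH3·THF oxazaborolidinone should give methyl (3R)-8-[(1S,2S,3S,6R)-2-allyl-3-bromo-2,6-dimethyl-6-(triethylsilyloxy)cyclohexyl]-3-hydroxy-2,2-dimethyloct-6-ynoate F1. Silylation (Et3SiOTf, 2,6-lutidine) should give the 3-(triethylsilyloxy) ester F2, and i-Bu2AlH at −78 °C the (3R)-2,2-dimethyl-3-(triethylsilyloxy)oct-6-ynal F3. BF3·OEt2-promoted intramolecular alkyne–aldehyde metathesis should then give 2-[(1S,2S,3S,6R)-2-allyl-3-bromo-2,6-dimethyl-6-(triethylsilyloxy)cyclohexyl]-1-[(4R)-3,3-dimethyl-4-(triethylsilyloxy)cyclohex-1-en-1-yl]ethan-1-one F4, whose secondary silyl ether is cleaved with PPTS in MeOH at 0 °C to reach 19.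

Step 11. SN2 displacement at the neopentylic carbinol may be slow, so that elimination or a Wagner–Meerwein methyl shift of the alkoxyphosphonium ion takes over. The fallback sets out from 19 and returns to 20 by separating activation from displacement. Tf2O and 2,6-di-tert-butyl-4-methylpyridine at −78 °C should give (1R)-4-{[(1S,2S,3S,6R)-2-allyl-3-bromo-2,6-dimethyl-6-(triethylsilyloxy)cyclohexyl]acetyl}-2,2-dimethylcyclohex-3-en-1-yl trifluoromethanesulfonate F5, which is treated cold with n-Bu4NBr in toluene so that a naked bromide inverts the centre.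

Step 13. The base may deprotonate the aldehyde α-CH2 instead of the ketone α′-CH2, the aldol may dehydrate, or the two new centres may form with the wrong relative configuration. The fallback sets out from 20 and returns to 22 through a regiospecific, non-basic enolate. LiN(SiMe3)2/Me3SiCl then N-bromosuccinimide should give 2-bromo-2-[(1S,2S,3S,6R)-2-allyl-3-bromo-2,6-dimethyl-6-(triethylsilyloxy)cyclohexyl]-1-[(4S)-4-bromo-3,3-dimethylcyclohex-1-en-1-yl]ethan-1-one F6. OsO4/NaIO4 cleavage should give the corresponding 2-(2-oxoethyl) aldehyde F7, and SmI2 in THF at −78 °C should close ring C by an intramolecular Reformatsky-type aldol through the chelated samarium enolate.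

Further compounds
F1 | step 10 | methyl (3R)-8-[(1S,2S,3S,6R)-2-allyl-3-bromo-2,6-dimethyl-6-(triethylsilyloxy)cyclohexyl]-3-hydroxy-2,2-dimethyloct-6-ynoate | C=CC[C@]1(C)[C@@H](Br)CC[C@@](C)(O[Si](CC)(CC)CC)[C@H]1CC#CCC[C@@H](O)C(C)(C)C(=O)OC
F2 | step 10 | methyl (3R)-8-[(1S,2S,3S,6R)-2-allyl-3-bromo-2,6-dimethyl-6-(triethylsilyloxy)cyclohexyl]-2,2-dimethyl-3-(triethylsilyloxy)oct-6-ynoate | C=CC[C@]1(C)[C@@H](Br)CC[C@@](C)(O[Si](CC)(CC)CC)[C@H]1CC#CCC[C@@H](O[Si](CC)(CC)CC)C(C)(C)C(=O)OC
F3 | step 10 | (3R)-8-[(1S,2S,3S,6R)-2-allyl-3-bromo-2,6-dimethyl-6-(triethylsilyloxy)cyclohexyl]-2,2-dimethyl-3-(triethylsilyloxy)oct-6-ynal | C=CC[C@]1(C)[C@@H](Br)CC[C@@](C)(O[Si](CC)(CC)CC)[C@H]1CC#CCC[C@@H](O[Si](CC)(CC)CC)C(C)(C)C=O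
F4 | step 10 | 2-[(1S,2S,3S,6R)-2-allyl-3-bromo-2,6-dimethyl-6-(triethylsilyloxy)cyclohexyl]-1-[(4R)-3,3-dimethyl-4-(triethylsilyloxy)cyclohex-1-en-1-yl]ethan-1-one | C=CC[C@]1(C)[C@@H](Br)CC[C@@](C)(O[Si](CC)(CC)CC)[C@H]1CC(=O)C2=CC(C)(C)[C@H](O[Si](CC)(CC)CC)CC2
F5 | step 11 | (1R)-4-{[(1S,2S,3S,6R)-2-allyl-3-bromo-2,6-dimethyl-6-(triethylsilyloxy)cyclohexyl]acetyl}-2,2-dimethylcyclohex-3-en-1-yl trifluoromethanesulfonate | C=CC[C@]1(C)[C@@H](Br)CC[C@@](C)(O[Si](CC)(CC)CC)[C@H]1CC(=O)C2=CC(C)(C)[C@H](OS(=O)(=O)C(F)(F)F)CC2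
F6 | step 13 | 2-bromo-2-[(1S,2S,3S,6R)-2-allyl-3-bromo-2,6-dimethyl-6-(triethylsilyloxy)cyclohexyl]-1-[(4S)-4-bromo-3,3-dimethylcyclohex-1-en-1-yl]ethan-1-one (both epimers at the new CHBr) | C=CC[C@]1(C)[C@@H](Br)CC[C@@](C)(O[Si](CC)(CC)CC)[C@H]1C(Br)C(=O)C2=CC(C)(C)[C@@H](Br)CC2
F7 | step 13 | 2-bromo-2-[(1S,2S,3S,6R)-3-bromo-2,6-dimethyl-2-(2-oxoethyl)-6-(triethylsilyloxy)cyclohexyl]-1-[(4S)-4-bromo-3,3-dimethylcyclohex-1-en-1-yl]ethan-1-one (both epimers at the new CHBr) | O=CC[C@]1(C)[C@@H](Br)CC[C@@](C)(O[Si](CC)(CC)CC)[C@H]1C(Br)C(=O)C2=CC(C)(C)[C@@H](Br)CC2
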